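The route rests on cutting the bond between C2 of the oxolane ring and C1 of the 3,4,5-trimethoxyphenyl ring. The feature exploited is the array O1–C2–C3–CH2OH. Drawn as O1–C2=C3–CH2OH, it is at once a cyclic enol ether and an allylic alcohol. A redox-relay Heck arylation of that 4,5-dihydrofuran with 5-iodo-1,2,3-trimethoxybenzene should do three things in one operation. It should forge the aryl–C2 bond, set C2 and C3 from the lone C4 stereocentre (aryl and hydrogen delivered syn, anti to the benzyl group), and turn CH2OH into an aldehyde that borohydride reduces in the same flask. The precursor is a flat dihydrofuranylmethanol with one stereocentre, made from an (S)-β-benzylbutyrolactone.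

Key step: step 8

Numbering used throughout: O1, C2 (aryl), C3 (CH2OH), C4 (benzyl), C5 (CH2) of the oxolane ring.
Assumption: the (R,R) antipode of Et-DuPhos is taken to give the (S)-acid 5, by analogy with the quadrant model for enamides; if the sense proves opposite, the (S,S) ligand is used and nothing else changes.

Step 1
Reactants: 1 3-hydroxy-4,5-dimethoxybenzaldehyde
Product: 2 3-(benzyloxy)-4,5-dimethoxybenzaldehyde
Conditions: BnBr, K2CO3, DMF, rt
Reagents that add atoms: benzyl bromide, BrCc1ccccc1
Why: Williamson ether synthesis on the only acidic OH; the aryl benzyl ether should withstand the alkoxide, homogeneous hydrogenation, hydride, acid and palladium steps that follow, and no stereocentre is created.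

Step 2
Reactants: 2 3-(benzyloxy)-4,5-dimethoxybenzaldehyde, 3 dimethyl succinate
Product: 4 (3E)-4-[3-(benzyloxy)-4,5-dimethoxyphenyl]-3-(methoxycarbonyl)but-3-enoic acid
Conditions: NaOMe, MeOH, reflux; then aq. HCl
Reagents that add atoms: none
Why: Stobbe condensation: the succinate enolate adds to the non-enolisable aldehyde, the aldolate closes to a paraconic ester lactone, and its E1cB opening gives the half-ester irreversibly as the carboxylate, with the aryl group trans to CO2Me (E) for steric reasons.

Step 3
Reactants: 4 (3E)-4-[3-(benzyloxy)-4,5-dimethoxyphenyl]-3-(methoxycarbonyl)but-3-enoic acid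
Product: 5 (3S)-4-[3-(benzyloxy)-4,5-dimethoxyphenyl]-3-(methoxycarbonyl)butanoic acid
Conditions: [Rh(cod)((R,R)-Et-DuPhos)]BF4 (0.5 mol %), NaOMe (10 mol %), H2 (5 bar), MeOH, rt
Reagents that add atoms: none
Why: Rhodium-catalysed asymmetric hydrogenation of a Stobbe-type itaconate half-ester: the CH2CO2 arm chelates rhodium as the amide carbonyl of an enamide does, the C2-symmetric bisphospholane then selects the alkene face and sets the S stereocentre (the later C4), and the homogeneous catalyst leaves the benzyl ether alone.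

Step 4
Reactants: 5 (3S)-4-[3-(benzyloxy)-4,5-dimethoxyphenyl]-3-(methoxycarbonyl)butanoic acid
Product: 6 (4S)-4-[3-(benzyloxy)-4,5-dimethoxybenzyl]oxolan-2-one
Conditions: KOH (1 equiv), EtOH; CaCl2, NaBH4, EtOH, −10 °C to rt; then 2 M HCl, rt
Reagents that add atoms: none
Why: Chemoselective borohydride reduction followed by lactonisation: calcium borohydride reduces the methyl ester but not the carboxylate salt, the low temperature keeps the stereocentre next to the ester from enolising, and acid closes the γ-lactone (5-exo-trig).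

Step 5
Reactants: 6 (4S)-4-[3-(benzyloxy)-4,5-dimethoxybenzyl]oxolan-2-one
Product: 7 (4S)-4-[3-(benzyloxy)-4,5-dimethoxybenzyl]-3-(hydroxymethylidene)oxolan-2-one (enol form of the α-formyl lactone, alkene geometry not defined)
Conditions: NaH, HCO2Et, THF, 0 °C to rt; then cold 1 M HCl
Reagents that add atoms: ethyl formate, CCOC=O
Why: Crossed Claisen condensation (α-formylation): ethyl formate cannot enolise, the lactone enolate forms only at C3, deprotonation of the β-dicarbonyl product drives the equilibrium, and the non-acidic C4 stereocentre is untouched.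

Step 6
Reactants: 7 (4S)-4-[3-(benzyloxy)-4,5-dimethoxybenzyl]-3-(hydroxymethylidene)oxolan-2-one
Product: 9 methyl (4S)-4-[3-(benzyloxy)-4,5-dimethoxybenzyl]-4,5-dihydrofuran-3-carboxylate, via 2-methoxyoxolane ester 8 (not isolated)
Conditions: cat. H2SO4, MeOH, reflux; solvent switch; cat. TsOH, toluene, reflux through 4 Å MS
Reagents that add atoms: methanol, CO
Why: Acyl-lactone rearrangement: acid methanolysis opens the lactone to the methyl ester, the freed C5 hydroxyl closes on the formyl carbon (5-exo-trig) to the mixed acetal 8, and acid-catalysed loss of methanol with trapping of the alcohol on sieves gives the push-pull enol ether ester, whose conjugation drives the elimination and erases the undefined centres at C2 and C3.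

Step 7
Reactants: 9 methyl (4S)-4-[3-(benzyloxy)-4,5-dimethoxybenzyl]-4,5-dihydrofuran-3-carboxylate
Product: 10 {(4S)-4-[3-(benzyloxy)-4,5-dimethoxybenzyl]-4,5-dihydrofuran-3-yl}methanol
Conditions: DIBAL-H (2.5 equiv), CH2Cl2, −78 °C; aq. Rochelle salt
Reagents that add atoms: none
Why: DIBAL-H 1,2-reduction of a vinylogous carbonate ester: two hydrides take CO2Me to CH2OH, the electron-rich C2=C3 bond is not attacked, and the basic tartrate work-up avoids ionisation of the acid-labile allylic alcohol, which belongs to the same isolable class as the 2-C-hydroxymethyl glycals.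

Step 8
Reactants: 10 {(4S)-4-[3-(benzyloxy)-4,5-dimethoxybenzyl]-4,5-dihydrofuran-3-yl}methanol, 11 5-iodo-1,2,3-trimethoxybenzene
Product: 13 {(2R,3S,4S)-4-[3-(benzyloxy)-4,5-dimethoxybenzyl]-2-(3,4,5-trimethoxyphenyl)oxolan-3-yl}methanol, via oxolane-3-carbaldehyde 12 (not isolated)
Conditions: Pd(OAc)2 (10 mol %), n-Bu4NCl, NaHCO3, 4 Å MS, DMF, 50 °C; then MeOH, NaBH4, 0 °C
Reagents that add atoms: none
Why: Oxidative addition of 11 gives an arylpalladium(II) species that adds syn across C2=C3 (aryl to C2, palladium to C3); β-hydride elimination from the CH2OH group, re-insertion that places hydrogen on C3 on the face palladium occupied, and loss of HPdX from the α-hydroxyalkylpalladium release aldehyde 12, which borohydride reduces in the same flask before it can enolise. The closest known reaction types are the Heck arylation of allylic alcohols to β-aryl aldehydes under ammonium chloride/bicarbonate conditions (redox-relay Heck reaction) and the Heck C-arylation of furanoid glycals at the carbon next to oxygen. No ring is closed, since the oxolane is already present as its 4,5-dihydrofuran. C2 is controlled by the C4 benzyl group, which shields one face of the flat ring so that arylpalladium adds anti to it, and C3 is controlled by the syn stereospecificity of insertion and chain walk, which leaves C3–H cis to the aryl group and hence CHO trans to aryl and cis to benzyl. Regioselectivity (aryl to C2) is secured twice, by the ring oxygen that polarises the enol ether and by C3 being fully substituted, and because C2–H ends anti to palladium the insertion cannot collapse to an aryl enol ether. The selectivity still needed is β-hydride elimination toward CH2OH rather than toward the syn C4–H; the hydridic carbinol C–H bonds, hydroxyl coordination and the irreversible exit as aldehyde favour it, as in the arylation of methallyl alcohol, where the aldehyde prevails although other β-hydrogens are on offer.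

Step 9
Reactants: 13 {(2R,3S,4S)-4-[3-(benzyloxy)-4,5-dimethoxybenzyl]-2-(3,4,5-trimethoxyphenyl)oxolan-3-yl}methanol
Product: 14 {(2R,3S,4S)-4-(3-hydroxy-4,5-dimethoxybenzyl)-2-(3,4,5-trimethoxyphenyl)oxolan-3-yl}methanol (CNP0121704.1)
Conditions: H2 (1 atm), 10 % Pd/C, EtOAc, rt
Reagents that add atoms: none
Why: Catalytic hydrogenolysis: under neutral conditions at 1 atm the aryl benzyl ether is cleaved much faster than the ring C2–O1 bond, so that interruption after uptake of one equivalent of hydrogen should leave the oxolane and its three stereocentres intact.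

Compound list
1 | 3-hydroxy-4,5-dimethoxybenzaldehyde | COc1cc(C=O)cc(O)c1OC | starting material
2 | 3-(benzyloxy)-4,5-dimethoxybenzaldehyde | COc1cc(C=O)cc(OCc2ccccc2)c1OC | intermediate
3 | dimethyl succinate | COC(=O)CCC(=O)OC | starting material
4 | (3E)-4-[3-(benzyloxy)-4,5-dimethoxyphenyl]-3-(methoxycarbonyl)but-3-enoic acid | COc1cc(/C=C(/C(=O)OC)CC(=O)O)cc(OCc2ccccc2)c1OC | intermediate
5 | (3S)-4-[3-(benzyloxy)-4,5-dimethoxyphenyl]-3-(methoxycarbonyl)butanoic acid | COc1cc(C[C@@H](CC(=O)O)C(=O)OC)cc(OCc2ccccc2)c1OC | intermediate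
6 | (4S)-4-[3-(benzyloxy)-4,5-dimethoxybenzyl]oxolan-2-one | COc1cc(C[C@@H]2COC(=O)C2)cc(OCc3ccccc3)c1OC | intermediate
7 | (4S)-4-[3-(benzyloxy)-4,5-dimethoxybenzyl]-3-(hydroxymethylidene)oxolan-2-one | COc1cc(C[C@@H]2COC(=O)C2=CO)cc(OCc3ccccc3)c1OC | intermediate
8 | methyl (4S)-4-[3-(benzyloxy)-4,5-dimethoxybenzyl]-2-methoxyoxolane-3-carboxylate (mixture at C2 and C3, not isolated) | COc1cc(C[C@@H]2COC(OC)C2C(=O)OC)cc(OCc3ccccc3)c1OC | intermediate
9 | methyl (4S)-4-[3-(benzyloxy)-4,5-dimethoxybenzyl]-4,5-dihydrofuran-3-carboxylate | COc1cc(C[C@@H]2COC=C2C(=O)OC)cc(OCc3ccccc3)c1OC | intermediate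
10 | {(4S)-4-[3-(benzyloxy)-4,5-dimethoxybenzyl]-4,5-dihydrofuran-3-yl}methanol | COc1cc(C[C@@H]2COC=C2CO)cc(OCc3ccccc3)c1OC | intermediate
11 | 5-iodo-1,2,3-trimethoxybenzene | COc1cc(I)cc(OC)c1OC | starting material
12 | (2R,3R,4S)-4-[3-(benzyloxy)-4,5-dimethoxybenzyl]-2-(3,4,5-trimethoxyphenyl)oxolane-3-carbaldehyde (not isolated) | COc1cc(C[C@@H]2CO[C@@H](c3cc(OC)c(OC)c(OC)c3)[C@@H]2C=O)cc(OCc3ccccc3)c1OC | intermediate
13 | {(2R,3S,4S)-4-[3-(benzyloxy)-4,5-dimethoxybenzyl]-2-(3,4,5-trimethoxyphenyl)oxolan-3-yl}methanol | COc1cc(C[C@@H]2CO[C@@H](c3cc(OC)c(OC)c(OC)c3)[C@@H]2CO)cc(OCc3ccccc3)c1OC | intermediate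
14 | {(2R,3S,4S)-4-(3-hydroxy-4,5-dimethoxybenzyl)-2-(3,4,5-trimethoxyphenyl)oxolan-3-yl}methanol | COc1cc(C[C@@H]2CO[C@@H](c3cc(OC)c(OC)c(OC)c3)[C@@H]2CO)cc(O)c1OC | target

Total step count: 9. Longest linear sequence: 9 steps (1 to 14).

Steps most likely to fail

Step 8.
- Insertion into the trisubstituted alkene may be slow.
- β-Hydride elimination may run toward the syn C4–H, followed by chain walking away from the carbinol carbon, which would erase C4.
- The enol may leave palladium before re-insertion, so that C3 is set by unselective protonation.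
- The aldehyde may enolise before it is reduced.

The fallback forms the same bond by ionic rather than organopalladium chemistry. It sets out from 10 and comes back at 13. Silylation of 10 (TBSCl, imidazole, DMF) gives the silyl ether F1. Addition of benzenesulfinic acid across the enol ether (CH2Cl2, rt), with protonation of C3 on the face away from the benzyl group, gives the 2-(phenylsulfonyl)oxolane F2. Commercial 3,4,5-trimethoxyphenylmagnesium bromide and ZnBr2 give bis(3,4,5-trimethoxyphenyl)zinc F3. Together with the magnesium bromide formed, F3 replaces the sulfonyl group through the C2 oxocarbenium ion, attacking anti to the C3 substituent, to give the arylated silyl ether F4. TBAF in THF then returns to 13.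

Step 6.
- The ring switch may stay incomplete.
- During the hot acid-catalysed loss of methanol, the C2 oxocarbenium ion may be captured by the electron-rich benzyl ring in a Friedel–Crafts ring closure.

The fallback builds the C3 carbon onto a preformed enol ether instead of rearranging a formyl lactone. It sets out from 6 and comes back at 10. DIBAL-H (1.1 equiv, −78 °C) gives the lactol F5. MsCl and Et3N (CH2Cl2, 0 °C to reflux) dehydrate it to the 2,3-dihydrofuran F6. Vilsmeier–Haack formylation (POCl3, DMF, 0 °C; aq. NaHCO3) at the nucleophilic β-carbon gives the β-alkoxy enal F7. NaBH4 in EtOH at 0 °C then gives 10.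

Step 9.
- Over-reduction may occur, that is hydrogenolysis of the benzylic C2–O1 bond of the ring alongside the debenzylation.

The fallback removes the benzyl ether while no benzylic ring ether exists and runs the end game on the free phenol. It sets out from 6 and comes back at 14.
- Hydrogenolysis of 6 (H2, Pd/C, EtOAc) gives the phenol lactone F8.
- Formylation with an extra equivalent of NaH gives the hydroxymethylidene lactone F9.
- Acidic methanol gives the methoxy acetal F10, and loss of methanol gives the dihydrofuran ester F11.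
- DIBAL-H (3.5 equiv) gives the allylic alcohol F12.
- The Heck arylation with 11 under the conditions of step 8 gives the aldehyde F13, and NaBH4 in the same flask gives 14.

Further compounds
F1 | step 8 | tert-butyl({(4S)-4-[3-(benzyloxy)-4,5-dimethoxybenzyl]-4,5-dihydrofuran-3-yl}methoxy)dimethylsilane | COc1cc(C[C@@H]2COC=C2CO[Si](C)(C)C(C)(C)C)cc(OCc3ccccc3)c1OC
F2 | step 8 | (3S,4S)-4-[3-(benzyloxy)-4,5-dimethoxybenzyl]-3-[(tert-butyldimethylsilyloxy)methyl]-2-(phenylsulfonyl)oxolane (mixture at C2) | COc1cc(C[C@@H]2COC([C@@H]2CO[Si](C)(C)C(C)(C)C)S(=O)(=O)c3ccccc3)cc(OCc4ccccc4)c1OC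
F3 | step 8 | bis(3,4,5-trimethoxyphenyl)zinc | COc1cc([Zn]c2cc(OC)c(OC)c(OC)c2)cc(OC)c1OC
F4 | step 8 | (2R,3S,4S)-4-[3-(benzyloxy)-4,5-dimethoxybenzyl]-3-[(tert-butyldimethylsilyloxy)methyl]-2-(3,4,5-trimethoxyphenyl)oxolane | COc1cc(C[C@@H]2CO[C@@H](c3cc(OC)c(OC)c(OC)c3)[C@@H]2CO[Si](C)(C)C(C)(C)C)cc(OCc3ccccc3)c1OC
F5 | step 6 | (4S)-4-[3-(benzyloxy)-4,5-dimethoxybenzyl]oxolan-2-ol (mixture at C2) | COc1cc(C[C@@H]2COC(O)C2)cc(OCc3ccccc3)c1OC
F6 | step 6 | (3S)-3-[3-(benzyloxy)-4,5-dimethoxybenzyl]-2,3-dihydrofuran | COc1cc(C[C@@H]2COC=C2)cc(OCc3ccccc3)c1OC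
F7 | step 6 | (4S)-4-[3-(benzyloxy)-4,5-dimethoxybenzyl]-4,5-dihydrofuran-3-carbaldehyde | COc1cc(C[C@@H]2COC=C2C=O)cc(OCc3ccccc3)c1OC
F8 | step 9 | (4S)-4-(3-hydroxy-4,5-dimethoxybenzyl)oxolan-2-one | COc1cc(C[C@@H]2COC(=O)C2)cc(O)c1OC
F9 | step 9 | (4S)-4-(3-hydroxy-4,5-dimethoxybenzyl)-3-(hydroxymethylidene)oxolan-2-one | COc1cc(C[C@@H]2COC(=O)C2=CO)cc(O)c1OC
F10 | step 9 | methyl (4S)-4-(3-hydroxy-4,5-dimethoxybenzyl)-2-methoxyoxolane-3-carboxylate (mixture at C2 and C3) | COc1cc(C[C@@H]2COC(OC)C2C(=O)OC)cc(O)c1OC
F11 | step 9 | methyl (4S)-4-(3-hydroxy-4,5-dimethoxybenzyl)-4,5-dihydrofuran-3-carboxylate | COc1cc(C[C@@H]2COC=C2C(=O)OC)cc(O)c1OC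
F12 | step 9 | 5-{[(3S)-4-(hydroxymethyl)-2,3-dihydrofuran-3-yl]methyl}-2,3-dimethoxyphenol | COc1cc(C[C@@H]2COC=C2CO)cc(O)c1OC
F13 | step 9 | (2R,3R,4S)-4-(3-hydroxy-4,5-dimethoxybenzyl)-2-(3,4,5-trimethoxyphenyl)oxolane-3-carbaldehyde | COc1cc(C[C@@H]2CO[C@@H](c3cc(OC)c(OC)c(OC)c3)[C@@H]2C=O)cc(O)c1OC
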